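**Plan**
- Retrosynthesis cuts the O1–C2 bond of ring C (the last bond made), then the C3=CH2 bond (methylene from an iminium salt), then the C3–aryl bond (α-arylation), then the acetyl–ring A bond. The pyran of ring B is built separately first.
- Enabling feature: C2 is a CH2 β to the C4 ketone and O1 is a ring-A phenol oxygen ortho to the acyl carbon. O1–C2 is therefore the conjugate-addition bond of a phenol to an α-aryl vinyl ketone, and C3 (α to C4, one H) is created by protonating the enol C3=C4–OH that the addition leaves.
- Ring A carries two equivalent oxygens ortho to the acyl group (future O1 and 5-OH), so either may close and no differentiation is needed.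
- Forward: the protected ring-A methyl ketone (steps 1–2) and the ring-B chromene bromide (step 3) are joined by α-arylation (step 4) and methylenated (step 5); ring C is closed last (step 6).
- Stereochemistry: C3 (S) is set in step 6 by a chiral phosphoric acid that also removes the two acetal groups, so the labile centre never meets base or a later deprotection.

Key step: step 6

Remark: compounds 2–4 and 9–12 carry two 1-ethoxyethyl acetal carbons and are used as mixtures of acetal epimers; these carbons leave in step 6.
Assumption: one enantiomer of TRIP [3,3′-bis(2,4,6-triisopropylphenyl)-1,1′-binaphthyl-2,2′-diyl hydrogen phosphate] is taken to deliver the proton to the face of enol 14 that gives (3S)-15; that enantiomer is chosen by a trial run.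

**Step 1**
Reactants: 1 5-methoxybenzene-1,3-diol
Product: 2 1,3-bis(1-ethoxyethoxy)-5-methoxybenzene
Conditions: ethyl vinyl ether (4 equiv), PPTS (5 mol %), CH2Cl2, 0 °C to rt
Reagents that add atoms: ethyl vinyl ether, C=COCC
Why: Acid-catalysed addition of both phenols to the vinyl ether (acetal protection) should give base-stable, acid-labile ethers that also direct the metalation of step 2.

**Step 2**
Reactants: 2 1,3-bis(1-ethoxyethoxy)-5-methoxybenzene
Product: 4 1-[2,6-bis(1-ethoxyethoxy)-4-methoxyphenyl]ethan-1-one, via aryllithium 3 (not isolated)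
Conditions: n-BuLi (1.1 equiv), THF, 0 °C; then MeC(O)N(OMe)Me, −78 °C to rt; H2O
Reagents that add atoms: N-methoxy-N-methylacetamide, CC(=O)N(C)OC
Why: Directed ortho-metalation should occur at the carbon between the two chelating acetal oxygens, and acylation of the aryllithium by the Weinreb amide should stop at the ketone because the tetrahedral chelate collapses only on work-up.

**Step 3**
Reactants: 5 5-bromo-2-hydroxy-4-methoxybenzaldehyde
Product: 8 6-bromo-7-methoxy-2,2-dimethyl-2H-chromene, via allylic alcohol 6 (not isolated), via ortho-quinone methide 7 (not isolated)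
Conditions: Me2C=CHMgBr (2.5 equiv), THF, 0 °C to rt; H2O; then PhMe, 110 °C
Reagents that add atoms: 2-methylprop-1-enylmagnesium bromide, CC(C)=C[Mg]Br
Why: Grignard 1,2-addition to the aldehyde should give an ortho-hydroxybenzyl allylic alcohol that loses water on heating to the ortho-quinone methide, whose oxa-6π electrocyclisation gives the 2H-chromene with the pyran position fixed by the aldehyde.

**Step 4**
Reactants: 4 1-[2,6-bis(1-ethoxyethoxy)-4-methoxyphenyl]ethan-1-one; 8 6-bromo-7-methoxy-2,2-dimethyl-2H-chromene
Product: 9 1-[2,6-bis(1-ethoxyethoxy)-4-methoxyphenyl]-2-(7-methoxy-2,2-dimethyl-2H-chromen-6-yl)ethan-1-one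
Conditions: Pd2(dba)3 (2 mol %), Xantphos (5 mol %), NaOtBu (1.3 equiv), PhMe, 80 °C
Reagents that add atoms: none
Why: Palladium-catalysed α-arylation of a methyl ketone enolate (Buchwald–Hartwig-type ketone arylation, oxidative addition of the bromide to zerovalent palladium) should give the deoxybenzoin, and the hindered partners should hold it at monoarylation.

**Step 5**
Reactants: 9 1-[2,6-bis(1-ethoxyethoxy)-4-methoxyphenyl]-2-(7-methoxy-2,2-dimethyl-2H-chromen-6-yl)ethan-1-one
Product: 12 1-[2,6-bis(1-ethoxyethoxy)-4-methoxyphenyl]-2-(7-methoxy-2,2-dimethyl-2H-chromen-6-yl)prop-2-en-1-one, via Mannich base 10 (not isolated), via trimethylammonium iodide 11 (not isolated)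
Conditions: LiN(SiMe3)2, THF, −78 °C; CH2=NMe2+ I−, −78 °C to rt; MeI, rt; aq NaHCO3, CH2Cl2, rt
Reagents that add atoms: Eschenmoser's salt (N,N-dimethylmethyleneiminium iodide), C=[N+](C)C.[I-]
Why: Mannich aminomethylation of the deprotonated deoxybenzoin, N-methylation and E1cB loss of trimethylamine is the standard all-basic α-methylenation of aryl benzyl ketones and should leave the acetals untouched.

**Step 6**
Reactants: 12 1-[2,6-bis(1-ethoxyethoxy)-4-methoxyphenyl]-2-(7-methoxy-2,2-dimethyl-2H-chromen-6-yl)prop-2-en-1-one
Product: 15 (3S)-5-hydroxy-7-methoxy-3-(7-methoxy-2,2-dimethyl-2H-chromen-6-yl)-2,3-dihydro-4H-chromen-4-one, via bis-phenol enone 13 (not isolated), via enol 14 (not isolated)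
Conditions: TRIP (10 mol %; enantiomer chosen for (3S)-15), MeOH (3 equiv), PhMe, 0 °C
Reagents that add atoms: none
Why: Proposed new method: the phosphoric acid should first pass both 1-ethoxyethyl groups to methanol (acid-catalysed transacetalisation), freeing 13 in a medium without base; one of its two ortho-hydroxyls then adds to the CH2 terminus of the acid-bound vinyl ketone (6-endo-trig oxa-Michael addition, closing ring C through O1–C2) to leave enol 14, which the same acid ketonises by a proton shuttle in which P=O accepts the enol O–H while P–OH delivers the proton to C3. The closest known reaction types are chiral Brønsted acid-catalysed cyclisation/enantioselective enol protonation cascades (Nazarov cyclisation–protonation, and protonation of silyl enol ethers or ketene imines of α-aryl carbonyl compounds with an alcohol or phenol as stoichiometric proton source) and the racemic closure of 2-hydroxyphenyl α-aryl vinyl ketones to isoflavanones. C3 is the only new stereocentre and is catalyst-controlled: the enol is held on the phosphate through its 4-OH and the neighbouring 5-OH, and the 3,3′-aryl groups of the acid must tell the bulky ortho-methoxy chromenyl group at C3 from the C2 methylene. Regioselectivity is not at stake because the two hydroxyls of ring A are interchanged by rotation about the aryl–carbonyl bond, so either closure gives the same enol and the unused hydroxyl becomes the chelated 5-OH. The step needs acid-bound proton delivery to outrun uncatalysed ketonisation, which the non-polar solvent, the absence of base and the low acidity of methanol should favour; the product, tied by the 5-OH···O=C4 hydrogen bond, should not enolise under these conditions.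

**Compound list**
1 | 5-methoxybenzene-1,3-diol (5-methoxyresorcinol) | COc1cc(O)cc(O)c1 | starting material
2 | 1,3-bis(1-ethoxyethoxy)-5-methoxybenzene (mixture of acetal epimers) | CCOC(C)Oc1cc(OC)cc(OC(C)OCC)c1 | intermediate
3 | [2,6-bis(1-ethoxyethoxy)-4-methoxyphenyl]lithium (not isolated) | CCOC(C)Oc1cc(OC)cc(OC(C)OCC)c1[Li] | intermediate
4 | 1-[2,6-bis(1-ethoxyethoxy)-4-methoxyphenyl]ethan-1-one (mixture of acetal epimers) | CCOC(C)Oc1cc(OC)cc(OC(C)OCC)c1C(C)=O | intermediate
5 | 5-bromo-2-hydroxy-4-methoxybenzaldehyde | COc1cc(O)c(C=O)cc1Br | starting material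
6 | rac-1-(5-bromo-2-hydroxy-4-methoxyphenyl)-3-methylbut-2-en-1-ol (not isolated) | COc1cc(O)c(C(O)C=C(C)C)cc1Br | intermediate
7 | (6Z)-4-bromo-3-methoxy-6-(3-methylbut-2-en-1-ylidene)cyclohexa-2,4-dien-1-one (not isolated) | O=C1C=C(OC)C(Br)=C/C1=C/C=C(C)C | intermediate
8 | 6-bromo-7-methoxy-2,2-dimethyl-2H-chromene | COc1cc2c(cc1Br)C=CC(C)(C)O2 | intermediate
9 | 1-[2,6-bis(1-ethoxyethoxy)-4-methoxyphenyl]-2-(7-methoxy-2,2-dimethyl-2H-chromen-6-yl)ethan-1-one (mixture of acetal epimers) | CCOC(C)Oc1cc(OC)cc(OC(C)OCC)c1C(=O)Cc1cc2c(cc1OC)OC(C)(C)C=C2 | intermediate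
10 | 1-[2,6-bis(1-ethoxyethoxy)-4-methoxyphenyl]-3-(dimethylamino)-2-(7-methoxy-2,2-dimethyl-2H-chromen-6-yl)propan-1-one (racemic at C2, acetal epimers, not isolated) | CCOC(C)Oc1cc(OC)cc(OC(C)OCC)c1C(=O)C(CN(C)C)c1cc2c(cc1OC)OC(C)(C)C=C2 | intermediate
11 | 3-[2,6-bis(1-ethoxyethoxy)-4-methoxyphenyl]-2-(7-methoxy-2,2-dimethyl-2H-chromen-6-yl)-N,N,N-trimethyl-3-oxopropan-1-aminium iodide (racemic at C2, acetal epimers, not isolated) | CCOC(C)Oc1cc(OC)cc(OC(C)OCC)c1C(=O)C(C[N+](C)(C)C)c1cc2c(cc1OC)OC(C)(C)C=C2.[I-] | intermediate
12 | 1-[2,6-bis(1-ethoxyethoxy)-4-methoxyphenyl]-2-(7-methoxy-2,2-dimethyl-2H-chromen-6-yl)prop-2-en-1-one (mixture of acetal epimers) | CCOC(C)Oc1cc(OC)cc(OC(C)OCC)c1C(=O)C(=C)c1cc2c(cc1OC)OC(C)(C)C=C2 | intermediate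
13 | 1-(2,6-dihydroxy-4-methoxyphenyl)-2-(7-methoxy-2,2-dimethyl-2H-chromen-6-yl)prop-2-en-1-one (not isolated) | COc1cc(O)c(C(=O)C(=C)c2cc3c(cc2OC)OC(C)(C)C=C3)c(O)c1 | intermediate
14 | 7-methoxy-3-(7-methoxy-2,2-dimethyl-2H-chromen-6-yl)-2H-chromene-4,5-diol (not isolated) | COc1cc(O)c2c(c1)OCC(c1cc3c(cc1OC)OC(C)(C)C=C3)=C2O | intermediate
15 | (3S)-5-hydroxy-7-methoxy-3-(7-methoxy-2,2-dimethyl-2H-chromen-6-yl)-2,3-dihydro-4H-chromen-4-one | COc1cc(O)c2c(c1)OC[C@H](c1cc3c(cc1OC)OC(C)(C)C=C3)C2=O | target

**Totals**
Total step count: 6. Longest linear sequence: 5 steps (1, 2, 4, 5, 6).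

**Steps most likely to fail**

1. Step 6 (proposed new method). Proton transfer to C3 outside the chiral acid (uncatalysed or methanol-mediated ketonisation of 14) would erode the enantiomeric purity. The acetal-derived oxocarbenium ion may also alkylate ring A before methanol traps it. Fallback with known chemistry, from 12 back to 15: PPTS in MeOH at rt should remove both acetals and let 13 close without control to the racemic isoflavanone F1. NaN(SiMe3)2 (2.2 equiv) and allyl chloroformate in THF at −78 °C should convert it into the bis(allyl carbonate) F2 (enol carbonate at O4, aryl carbonate at O5). Pd2(dba)3 with t-Bu-PHOX (the antipode that furnishes (3S)-15) and Meldrum's acid in dioxane at rt should then ionise both carbonates at zerovalent palladium, lose CO2 and protonate the palladium enolate enantioselectively. This decarboxylative asymmetric protonation is an established reaction type for 3-aryl chroman-4-ones, and it gives 15 directly because the aryl carbonate is cleaved by the same catalyst.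

2. Step 4. Coupling of the hindered enolate with the ortho-substituted bromide may be slow, so that diarylation of the more acidic product or Heck-type insertion into the chromene double bond takes over. Fallback, from 4 and 8 back to 9, with the polarity reversed: 4 is brominated through its enolate (LiN(SiMe3)2, THF, −78 °C, then NBS) to the α-bromo ketone F3. Bromide 8 is converted by n-BuLi (THF, −78 °C) into the aryllithium F4 and by ZnCl2 into the arylzinc chloride F5. Nickel-catalysed Negishi coupling of F3 with F5 (NiCl2(dme), 2,2′-bipyridine, THF/DMA, rt) should give 9 without any enolate of the product being present.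

3. Step 5. Unreacted enolate of 9 may add to the newly formed vinyl ketone (dimerisation), or the acetals may be lost during quaternisation. Fallback, from 9 back to 12, without an enolate in the olefination: base-mediated aerobic oxidation of the benzylic methylene (DABCO, air, DMF, 80 °C) should give the 1,2-diketone F6. One equivalent of Ph3P=CH2 (THF, −78 to 0 °C, Wittig olefination) should then methylenate only the carbonyl next to ring B, the one next to ring A being shielded by its two ortho acetal ethers.

**Further compounds**
F1 | step 6 | rac-5-hydroxy-7-methoxy-3-(7-methoxy-2,2-dimethyl-2H-chromen-6-yl)-2,3-dihydro-4H-chromen-4-one | COc1cc(O)c2c(c1)OCC(c1cc3c(cc1OC)OC(C)(C)C=C3)C2=O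
F2 | step 6 | 7-methoxy-3-(7-methoxy-2,2-dimethyl-2H-chromen-6-yl)-2H-chromene-4,5-diyl bis(prop-2-en-1-yl) bis(carbonate) | COc1cc(OC(=O)OCC=C)c2c(c1)OCC(c1cc3c(cc1OC)OC(C)(C)C=C3)=C2OC(=O)OCC=C
F3 | step 4 | 1-[2,6-bis(1-ethoxyethoxy)-4-methoxyphenyl]-2-bromoethan-1-one | CCOC(C)Oc1cc(OC)cc(OC(C)OCC)c1C(=O)CBr
F4 | step 4 | (7-methoxy-2,2-dimethyl-2H-chromen-6-yl)lithium | [Li]c1cc2c(cc1OC)OC(C)(C)C=C2
F5 | step 4 | chlorido(7-methoxy-2,2-dimethyl-2H-chromen-6-yl)zinc | Cl[Zn]c1cc2c(cc1OC)OC(C)(C)C=C2
F6 | step 5 | 1-[2,6-bis(1-ethoxyethoxy)-4-methoxyphenyl]-2-(7-methoxy-2,2-dimethyl-2H-chromen-6-yl)ethane-1,2-dione | CCOC(C)Oc1cc(OC)cc(OC(C)OCC)c1C(=O)C(=O)c1cc2c(cc1OC)OC(C)(C)C=C2
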